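All runs were computed from invented constants.

- In a one-step world the left-handed substrate halves again and again while the right-handed substrate stands still, so the ratio [left-handed substrate]/[right-handed substrate] starts at one and must fall to 0.0256 for the wanted excess; the number of halvings this takes, the half-life count, 5.29, is what you carry from flask to flask.

common to all: left-handed substrate 0.052 M; right-handed substrate 0.052 M

| charge | coupling partner | free catalyst | remark | time |
|---|---|---|---|---|
| eta | 2 equiv | 0.05 mol% | run made earlier |  |
| beta | 2 equiv | 0.075 mol% | run made earlier |  |
| alpha | 4 equiv | 0.1 mol% | run made earlier |  |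
| flask | 2.00 equiv | 0.1 mol% |  | 30 h |

- eta (time / h: right-handed substrate / %, left-handed substrate / %): 3.00: 49.1, 27.3; 8.00: 49.5, 8.2; 15.0: 47.8, 1.0; 25.0: 45.9, 0.3
- beta (time / h: right-handed substrate / %, left-handed substrate / %): 6.00: 49.7, 5.7; 12.0: 46.6, 0.8; 20.0: 44.2, 0; 25.0: 43.3, 0
- alpha (time / h: right-handed substrate / %, left-handed substrate / %): 6.00: 43.1, 0.1; 12.0: 37.4, 0.3; 20.0: 30.7, 0; 25.0: 26.4, 0.4

(each reading ± 0.5 percentage points)

- whether the excess of right-handed substrate over left-handed substrate among what is left of the two reaches 95% by 30 h (yes / no)
- the highest excess of right-handed substrate over left-handed substrate among what is left of the two up to 30 h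

- free catalyst is single-handed; left-handed substrate and right-handed substrate are mirror images of each other, charged as a racemate, each of them at the stated concentration
- steps that have been proposed: free catalyst + left-handed substrate <-> catalyst intermediate A; free catalyst + right-handed substrate <-> catalyst intermediate B; coupling partner + catalyst intermediate A -> free catalyst + left-handed product; coupling partner + catalyst intermediate B -> free catalyst + right-handed product; free catalyst <-> dormant form; left-handed product <-> right-handed product; coupling partner -> decomposition product

- Take the main step first: the eta readings of left-handed substrate give a pseudo-first-order constant of 0.241 h⁻¹, the beta readings give 0.327 h⁻¹, roughly in step with loading, so scaling eta by loading gives this flask 0.481 h⁻¹, a half-life of 1.44 h, and the count is finished after 7.61 h.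

- Now let the right-handed substrate react too: the beta readings give 0.00726 h⁻¹, which is 0.00967 h⁻¹ at this flask's loading, far slower than the left-handed decay, a selectivity factor of 49.7, so the ratio falls at the difference of the two and your time moves to 7.77 h.

- The remaining steps you do not add separately, since the eta constant was read with them present, so the number stays; this flask's 30 h then holds 20.4 halvings, well beyond the count, and you commit to yes with a top near 100%.

- The forecast, made on its own rates, says yes with a top of 99.9%, between 99% and 100%, on the ground “By 30 h the left-handed substrate is essentially gone”.

- This flask gives yes and a top of 100%.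

    free catalyst + left-handed substrate ⇌ catalyst intermediate A (K = 110 M⁻¹, k = 24000 M⁻¹ min⁻¹)
    free catalyst + right-handed substrate ⇌ catalyst intermediate B (K = 8.70 M⁻¹, k = 1100 M⁻¹ min⁻¹)
    coupling partner + catalyst intermediate A → free catalyst + left-handed product (k = 79.0 M⁻¹ min⁻¹)
    coupling partner + catalyst intermediate B → free catalyst + right-handed product (k = 12.0 M⁻¹ min⁻¹)
    free catalyst ⇌ dormant form (K = 0.480, k = 0.00440 min⁻¹)
    left-handed product ⇌ right-handed product (k = 2.20 × 10⁻⁴ min⁻¹)
    coupling partner → decomposition product (k = 1.40 × 10⁻⁵ min⁻¹)

- This flask reaches the wanted excess at 6.73 h, so the count gives an average halving time of the ratio of 1.27 h. On the beta run the same count, with eta scaled to beta's loading, gives 10.2 h, and the beta readings bracket that time, with an excess read as 79.4% at 6.00 h and 96.6% at 12.0 h. The largest single effect behind this flask's yes is the reaction of free catalyst + left-handed substrate to catalyst intermediate A, both ways: in the run without it, the part of the two substrates charged together that has reacted at 30.0 h goes from 60.1% to 19.4%.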